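**Partner factor.** Start with the partner. Ash repeats dawn's temperature and catalysts with less partner, so I compare the two at one time, and time drops out of the ratio of their rates. From dawn to ash the partner factor is 0.451: the [partner] charged in the new flask over the [partner] charged in the old one.

| setting | autumn | dawn | summer | ash | maple | alder |
|---|---|---|---|---|---|---|
| substrate | 0.27 M | 0.27 M | 0.27 M | 0.27 M | 0.27 M | 0.27 M |
| partner | 0.36 M | 0.57 M | 0.257 M | 0.257 M | 0.257 M | 0.257 M |
| free catalyst | 2.6 mM | 2.6 mM | 3.9 mM | 2.6 mM | 2.6 mM | 2.6 mM |
| second catalyst | 0.59 mM | 0.59 mM | 0.59 mM | 0.59 mM | 0.59 mM | 0.59 mM |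
| temperature | 25 °C | 60 °C | 25 °C | 60 °C | 30 °C | 90 °C |
| remark | run made earlier | run made earlier | run made earlier |  |  |  |
| time |  |  |  | 15 min | 15 min | 15 min |

| run | time / min | target / % |
|---|---|---|
| autumn | 6.00 | 0.2 |
| autumn | 12.0 | 0.2 |
| autumn | 30.0 | 0.7 |
| autumn | 60.0 | 2.1 |
| dawn | 3.00 | 2.0 |
| dawn | 6.00 | 5.8 |
| dawn | 10.0 | 12.1 |
| dawn | 12.0 | 15.0 |
| summer | 6.00 | 0.3 |
| summer | 12.0 | 0 |
| summer | 30.0 | 1.3 |
| summer | 60.0 | 1.9 |

(standard deviation of a reading: 0.3 percentage points)

1. which flask leads in amount of target, in percent of the substrate charged ("all alike" within 1.5 percentage points) (ash / maple / alder / all alike)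
2. how much target is there at the end, in percent of the substrate charged: ash
3. how much target is there at the end, in percent of the substrate charged: maple
4. how much target is there at the end, in percent of the substrate charged: alder

- a reading or a percentage of target counts all its forms, free or not

**Two extremes.** Dawn's line from 6.00 min to 12.0 min, carried on to 15 min, reaches 19.6 %. If partner's step has no say in the rate, ash lies on that line. If partner's step is the rate-limiting step throughout, the rate scales with the factor and ash reads 8.84 %.

**Between them.** Dawn's slow start, 2.0 % by 3.00 min, suggests that something fills up before target appears, so I give an earlier step a share in the rate. I assume target consumes partner, so partner's step keeps a share too. Autumn and summer don't separate these: from autumn to summer, [partner] goes to 0.714 of its value while [free catalyst] goes to 1.50 times its value, so the two settings change at once in opposite directions, and the last readings of the two runs differ by 0.2 percentage points against a scatter of 0.3 points. I commit to the geometric mean of the extremes, 13.2 %.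

**The forecast.** It names alder as leader, with ash at 12 %, less than my figure, maple at 0.5 % and alder at 65 %. Its ground for ash: “Assuming partial partner dependence, ash runs at about 1 %/min.”

**The flasks.** alder leads with 55.9 %; ash holds 12.0 % and maple 0.329 %, crystals counted in target.

    substrate + free catalyst ⇌ free catalyst + open intermediate (K = 0.360, k = 1.20 M⁻¹ s⁻¹, Ea = 39.0 kJ mol⁻¹, ΔH = −14.0 kJ mol⁻¹)
    second catalyst + open intermediate ⇌ catalyst intermediate (K = 21.0 M⁻¹, k = 19.0 M⁻¹ s⁻¹, Ea = 36.0 kJ mol⁻¹, ΔH = 31.0 kJ mol⁻¹)
    partner + catalyst intermediate → second catalyst + target (k = 7.60 M⁻¹ s⁻¹, Ea = 65.0 kJ mol⁻¹)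
    crystals ⇌ target, rate k4*(cs4 - [target]) while solid is left; crystals form when [target] > cs4 (solubility = 6.20 mM, k = 0.120 s⁻¹)
    (constants at 90 °C)

**Stock first.** In ash at 4.36 min, open intermediate is made 3.90 times as fast as it is used up, and at 15.0 min it holds 24.9 % of the substrate against 12.0 % as target. Ash over dawn carried to 15 min (19.7 %) is 0.609, more than the partner factor 0.451 and less than 1. Autumn given maple's partner has a factor of 0.714, and at 60.0 min its target goes from 2.15 % to 1.56 %, a ratio of 0.726.

The data stem from a simulated flask for substances that don't exist; the scatter is artificial.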